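**Plan**

- Retrosynthesis: the crotonate C–O bonds at C8 and C9 and the lactone bond O–C6 are cut first (C12 returns to the methyl of an isopropenyl group on C7). Then C3–C4 of the ten-membered ring is cut while C1–C6 is re-formed. Last come C1–C2 (ethynyl) and C6–C5 (allyl).
- Enabling feature: in the carbocycle C1–C10 the unit C1(=O)–C2=C3–C4, followed by C5 and C6, is the retron of an alkynyl oxy-Cope shift. The remaining ring atoms C1, C6, C7, C8, C9, C10 with the C11–C13 branch on C7 are the skeleton of (R)-carvone.
- Forward order: the bought six-membered ring is oxygenated at C8, C9 and C10, then given a propenyl group at C6 and an ethynyl group at C1. The ten-membered ring arises from it by four-carbon ring expansion (step 14), the γ-lactone ring closes afterwards by iodolactonisation, and the crotonates come last.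
- Stereochemistry: C7 is carvone's centre. C10, C9 and C8 follow from two hydroxyl-directed epoxidations on the isopropenyl face, each opened trans-diaxially at C9. The sacrificial C6 is set by kinetic protonation and C1 by equatorial acetylide addition. C4 is relayed from C6 through the chair transition state, and C6–O comes from anti addition to the (E)-C5=C6 alkene.

Key step: step 14

Conventions and assumption: every intermediate carries the locants of the target carbocycle (C1 ketone carbon, C2=C3, C4 CHMe, C5, C6 lactone CH–O, C7, C8 and C9 acyloxy carbons, C10 C(OH)Me, C11–C13 the branch on C7). In the cyclohexane intermediates α is the ring face carrying the C7 isopropenyl group and β the opposite face. The C5 centre of (R)-carvone is taken as C7 of the target.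

**Route**

Step 1
Reactants: 1 (R)-carvone
Product: 2 cis-carveol (C1–OH α)
Conditions: NaBH4, CeCl3·7H2O, MeOH, −78 °C
Reagents that add atoms: none
Why: Luche reduction adds hydride 1,2 to the enone along the axial trajectory of the half-chair with equatorial isopropenyl, so the new C1 carbinol should carry its hydroxyl cis to the isopropenyl group (α).

Step 2
Reactants: 2 cis-carveol
Product: 3 9α,10α-epoxy alcohol
Conditions: VO(acac)2 (cat.), t-BuOOH, CH2Cl2, 0 °C to rt
Reagents that add atoms: tert-butyl hydroperoxide, CC(C)(C)OO
Why: Hydroxyl-directed vanadium-catalysed epoxidation of the allylic alcohol delivers oxygen to C9=C10 on the face of the C1 hydroxyl, which sets C9 and C10 (oxygen α) and leaves the unactivated isopropenyl alkene alone.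

Step 3
Reactants: 3 9α,10α-epoxy alcohol
Product: 5 C1 4-methoxybenzyl (PMB) ether of 3, via sodium alkoxide 4 (not isolated)
Conditions: NaH, THF/DMF, 0 °C; 4-MeOC6H4CH2Cl, Bu4NI (cat.), rt
Reagents that add atoms: 4-methoxybenzyl chloride, COc1ccc(CCl)cc1
Why: Williamson etherification of the secondary alkoxide installs a C1 protecting group that survives hot hydroxide and is later removed oxidatively, and the alkoxide cannot open the oxirane because both lie on the same face.

Step 4
Reactants: 5 PMB ether
Product: 8 tertiary allylic alcohol (C8=C9; C10–OH α), via hydroxy selenide 6 (not isolated), via selenoxide 7 (not isolated)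
Conditions: (PhSe)2, NaBH4, EtOH, reflux; then H2O2 (30%), pyridine, THF, 0 °C to rt
Reagents that add atoms: none
Why: Selenide opening and selenoxide syn-elimination (epoxide to allylic alcohol transposition): PhSe− attacks the secondary C9 from the β face in a trans-diaxial opening that keeps the isopropenyl group equatorial, and the selenoxide can only eliminate toward C8 because C10 has no hydrogen, so the C10 carbinol (OH α) set in step 2 is kept.

Step 5
Reactants: 8 tertiary allylic alcohol
Product: 9 8α,9α-epoxy alcohol
Conditions: VO(acac)2 (cat.), t-BuOOH, toluene, rt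
Reagents that add atoms: tert-butyl hydroperoxide, CC(C)(C)OO
Why: A second hydroxyl-directed vanadium-catalysed epoxidation, now guided by the tertiary allylic C10 hydroxyl, should place the oxirane on the α face of C8=C9 (new centres C8 and C9) and again spare the isopropenyl group.

Step 6
Reactants: 9 8α,9α-epoxy alcohol
Product: 10 triol (C8–OH α; C9–OH β; C10–OH α)
Conditions: KOH, DMSO/H2O, 100 °C
Reagents that add atoms: water, O
Why: SN2 epoxide hydrolysis under Fürst–Plattner control: hydroxide attacks C9 from the β face because only this trans-diaxial opening runs through a chair with the isopropenyl, methyl and OPMB groups equatorial (attack at C8 would force them axial and meet the C10 methyl syn-axially), which inverts C9 to OH β and keeps the α oxygen at C8, while the syn C10 alkoxide cannot start a Payne shift.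

Step 7
Reactants: 10 triol
Product: 11 tris(methoxymethyl) ether
Conditions: MeOCH2Cl, i-Pr2NEt, NaI (cat.), ClCH2CH2Cl, 60 °C
Reagents that add atoms: chloromethyl methyl ether, COCCl
Why: Alkylation with MeOCH2Cl under iodide catalysis converts all three hydroxyls, the tertiary one included, into acetal ethers that are stable to amide bases, acetylides and KH and cannot migrate to the later C1 alkoxide.

Step 8
Reactants: 11 tris(methoxymethyl) ether
Product: 12 C1 alcohol (OH α)
Conditions: DDQ, CH2Cl2/pH 7 buffer, 0 °C to rt
Reagents that add atoms: none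
Why: Oxidative PMB cleavage with DDQ proceeds through the benzylic oxocarbenium ion and water, freeing C1–OH without touching the MOM ethers or the isopropenyl group.

Step 9
Reactants: 12 C1 alcohol
Product: 13 tris-MOM cyclohexanone
Conditions: Dess–Martin periodinane, CH2Cl2, rt
Reagents that add atoms: none
Why: Dess–Martin oxidation of the hindered secondary alcohol gives the C1 ketone, whose only enolisable position is C6 because C10 is quaternary.

Step 10
Reactants: 13 tris-MOM cyclohexanone; 14 allyl bromide
Product: 16 6β-allyl ketone, via lithium enolate 15 (not isolated)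
Conditions: LiN(i-Pr)2, THF, −78 °C; 14, DMPU, −78 to −20 °C
Reagents that add atoms: allyl bromide, C=CCBr
Why: Alkylation of the regiodefined lithium enolate with allyl bromide forms the C6–C5 bond, expected anti to the neighbouring isopropenyl group (β), and either C6 epimer is usable because this centre is reset in step 12.

Step 11
Reactants: 16 6β-allyl ketone
Product: 17 6β-[(E)-prop-1-enyl] ketone
Conditions: RuHCl(CO)(PPh3)3 (cat.), toluene, 80 °C
Reagents that add atoms: none
Why: Ruthenium hydride catalysed alkene isomerisation (hydrometalation and β-hydride elimination) moves the terminal double bond by one position to the (E)-propenyl isomer, favoured because a (Z)-methyl would clash with the branched C6, while the 1,1-disubstituted isopropenyl group does not react.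

Step 12
Reactants: 17 6β-[(E)-prop-1-enyl] ketone
Product: 19 6α-[(E)-prop-1-enyl] ketone, via lithium dienolate 18 (not isolated)
Conditions: LiN(i-Pr)2, THF, −78 °C; then inverse quench into AcOH/THF, −78 °C
Reagents that add atoms: none
Why: Deprotonation and kinetic protonation of the dienolate: A(1,2) strain with the C6 propenyl group holds the C7 isopropenyl group pseudoaxial, so the proton should enter C6 axially from the β face anti to it, which places the propenyl group α (cis to isopropenyl) and also returns any conjugated isomer to the β,γ-unsaturated ketone.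

Step 13
Reactants: 19 6α-[(E)-prop-1-enyl] ketone; 20 ethynyltrimethylsilane
Product: 22 1β-ethynyl-1α-hydroxy-6α-[(E)-prop-1-enyl]cyclohexane, via silylalkynyl carbinol 21 (not isolated)
Conditions: 20, n-BuLi, THF, −78 °C; CeCl3, −78 °C; then 19; aq NH4Cl; then K2CO3 (cat.), MeOH, rt
Reagents that add atoms: ethynyltrimethylsilane, C#C[Si](C)(C)C
Why: 1,2-Addition of the weakly basic organocerium acetylide (no enolisation at the doubly activated C6–H) should occur equatorially from the β face, because in the chair with the three MOM ethers and the propenyl group equatorial the axial C7 isopropenyl group blocks the axial α trajectory, giving ethynyl β and hydroxyl α at C1, and methanolysis of the C–Si bond then frees the terminal alkyne.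

Step 14
Reactants: 22 1β-ethynyl-1α-hydroxy-6α-[(E)-prop-1-enyl]cyclohexane
Product: 25 (2Z,5E)-cyclodeca-2,5-dienone, via potassium alkoxide 23 (not isolated), via potassium allenolate 24 (not isolated)
Conditions: KH, THF, 0 °C; then 18-crown-6, 0 °C to rt; inverse quench into AcOH/THF, −78 °C
Reagents that add atoms: none
Why: Anionic alkynyl oxy-Cope rearrangement: the crown-ether-separated C1 alkoxide weakens the C1–C6 bond and a [3,3]-sigmatropic shift joins the alkyne terminus C3 to the propenyl terminus C4 while C1–C6 breaks, the closest known reaction type being the anionic oxy-Cope ring expansion of 1-alkynyl-2-alkenylcyclohexanols to cyclodeca-2,5-dienones. The ten-membered ring is not closed end to end but arises by four-carbon expansion of the six-membered ring through a six-centre chair-like transition state (atoms C1 to C6) in which the β-ethynyl and α-propenyl groups are both equatorial on the cyclohexane and the alkoxide is axial. In that chair C7 is equatorial at C6, which gives the (E)-C5=C6 alkene, and the methyl group of the (E)-propenyl unit is equatorial at C4, so C3 bonds to one face of C4 only and the configuration of C6, which itself becomes sp2, is relayed to C4, the one new stereocentre. The potassium allenolate is protonated at C2 in the plane of the C3 substituents from the side of the C3 hydrogen, which gives the cis enone that the ten-membered ring also prefers. The step needs the correct C4 configuration and no base-induced migration of the skipped diene: the former is secured by the trans relation of the ethynyl and propenyl groups and the (E)-propenyl geometry fixed in steps 11 to 13, the latter by KH (no amine to shuttle protons) and a cold inverse quench into acetic acid.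

Step 15
Reactants: 25 (2Z,5E)-cyclodeca-2,5-dienone
Product: 26 allylic alcohol (C12 hydroxymethyl)
Conditions: SeO2 (cat.), t-BuOOH, CH2Cl2, rt
Reagents that add atoms: selenium dioxide, O=[Se]=O; tert-butyl hydroperoxide, CC(C)(C)OO
Why: Selenium dioxide allylic oxidation (ene reaction then [2,3]-shift) hydroxylates the methyl group of the 1,1-disubstituted isopropenyl alkene, the most nucleophilic double bond present, since the enone is electron-poor and the disubstituted C5=C6 alkene offers only methine hydrogens.

Step 16
Reactants: 26 allylic alcohol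
Product: 28 acrylic acid (C12 carboxylic acid), via enal 27 (not isolated)
Conditions: Dess–Martin periodinane, CH2Cl2, rt; then NaClO2, NaH2PO4, 2-methyl-2-butene, t-BuOH/H2O, 0 °C
Reagents that add atoms: sodium chlorite, [Na+].[O-]Cl=O
Why: Dess–Martin oxidation of the allylic alcohol followed by Pinnick oxidation of the 2-substituted acrolein gives the acrylic acid under buffered, non-basic conditions that spare the skipped dienone, with 2-methyl-2-butene removing the HOCl formed.

Step 17
Reactants: 28 acrylic acid
Product: 29 5-iodo-12,6-lactone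
Conditions: I2, NaHCO3, MeCN, 0 °C, dark
Reagents that add atoms: iodine, II
Why: Iodolactonisation: iodine activates C5=C6, the only electron-rich alkene, and the C12 carboxylate closes 5-exo on C6 anti to iodine, and because the ring bond C7–C8 cannot eclipse an (E) double bond in the ten-membered ring the arm on C7 reaches only the face of C6 that leaves H6 and H7 anti, which is the trans-fused lactone with the C6 configuration of the target.

Step 18
Reactants: 29 5-iodo-12,6-lactone
Product: 30 tris-MOM α-methylene lactone
Conditions: Bu3SnH, Et3B (cat.), air, toluene, 0 °C to rt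
Reagents that add atoms: none
Why: Radical chain dehalogenation with Bu3SnH replaces the C5 iodine by hydrogen, the C5 radical having no favourable cyclisation onto the enone or the methylene lactone, so the C6 centre set in step 17 is kept.

Step 19
Reactants: 30 tris-MOM α-methylene lactone
Product: 31 8,9,10-triol lactone
Conditions: HCl (1.25 M in MeOH), 40 °C
Reagents that add atoms: none
Why: Acid-catalysed acetal exchange with methanol removes the three MOM groups as dimethoxymethane under conditions that α-methylene lactones, enones and the tertiary ketol are expected to tolerate.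

Step 20
Reactants: 31 8,9,10-triol lactone; 32 (E)-crotonic anhydride
Product: 33 target CNP0223772.1
Conditions: 32, DMAP (cat.), Et3N, CH2Cl2, 0 °C to rt
Reagents that add atoms: (E)-crotonic anhydride, C/C=C/C(=O)OC(=O)/C=C/C
Why: DMAP-catalysed acylation esterifies the two secondary hydroxyls at C8 and C9 while the tertiary C10 carbinol beside the ketone is too hindered to react, and the anhydride avoids the ketene pathway that can deconjugate crotonyl chloride.

**Compound list**

1 | (R)-carvone | CC1=CC[C@H](CC1=O)C(C)=C | starting material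
2 | (1R,5R)-cis-carveol (C1–OH α, cis to isopropenyl; C9=C10) | C1[C@H](C(C)=C)CC=C(C)[C@@H]1O | intermediate
3 | 9α,10α-epoxy-cis-carveol (oxirane O and C1–OH both α) | C1[C@H](C(C)=C)C[C@@H]2O[C@]2(C)[C@@H]1O | intermediate
4 | sodium alkoxide of 3 | C1[C@H](C(C)=C)C[C@@H]2O[C@]2(C)[C@@H]1[O-].[Na+] | intermediate
5 | C1 4-methoxybenzyl ether of 3 | C1[C@H](C(C)=C)C[C@@H]2O[C@]2(C)[C@@H]1OCc3ccc(OC)cc3 | intermediate
6 | hydroxy selenide (C9–SePh β, C10–OH α, C1–OPMB α) | C1[C@H](C(C)=C)C[C@@H]([Se]c2ccccc2)[C@](C)(O)[C@@H]1OCc3ccc(OC)cc3 | intermediate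
7 | selenoxide of 6 | C1[C@H](C(C)=C)C[C@@H]([Se](=O)c2ccccc2)[C@](C)(O)[C@@H]1OCc3ccc(OC)cc3 | intermediate
8 | tertiary allylic alcohol (C8=C9, C10–OH α and C10–Me β, C1–OPMB α) | C1[C@H](C(C)=C)C=C[C@](C)(O)[C@@H]1OCc3ccc(OC)cc3 | intermediate
9 | 8α,9α-epoxide of 8 | C1[C@H](C(C)=C)[C@@H]2O[C@@H]2[C@](C)(O)[C@@H]1OCc3ccc(OC)cc3 | intermediate
10 | triol (C8–OH α, C9–OH β, C10–OH α, C1–OPMB α) | C1[C@H](C(C)=C)[C@H](O)[C@@H](O)[C@](C)(O)[C@@H]1OCc3ccc(OC)cc3 | intermediate
11 | 8,9,10-tris(methoxymethyl) ether of 10 | C1[C@H](C(C)=C)[C@H](OCOC)[C@@H](OCOC)[C@](C)(OCOC)[C@@H]1OCc3ccc(OC)cc3 | intermediate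
12 | C1 alcohol (OH α) with 8α,9β,10α-tris(methoxymethoxy) groups | C1[C@H](C(C)=C)[C@H](OCOC)[C@@H](OCOC)[C@](C)(OCOC)[C@@H]1O | intermediate
13 | cyclohexanone (C1 ketone, C7 isopropenyl α, OMOM at C8 α, C9 β, C10 α, C10–Me β) | C1[C@H](C(C)=C)[C@H](OCOC)[C@@H](OCOC)[C@](C)(OCOC)C1=O | intermediate
14 | allyl bromide | C=CCBr | starting material
15 | lithium enolate of 13 (C1(OLi)=C6) | [Li+].[O-]C1=C[C@H](C(C)=C)[C@H](OCOC)[C@@H](OCOC)[C@]1(C)OCOC | intermediate
16 | 6β-allyl ketone (allyl trans to isopropenyl) | C=CC[C@H]1[C@H](C(C)=C)[C@H](OCOC)[C@@H](OCOC)[C@](C)(OCOC)C1=O | intermediate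
17 | 6β-[(E)-prop-1-enyl] ketone | C/C=C/[C@H]1[C@H](C(C)=C)[C@H](OCOC)[C@@H](OCOC)[C@](C)(OCOC)C1=O | intermediate
18 | lithium dienolate of 17 (C1(OLi)=C6–C5=C4) | [Li+].[O-]C1=C(/C=C/C)[C@H](C(C)=C)[C@H](OCOC)[C@@H](OCOC)[C@]1(C)OCOC | intermediate
19 | 6α-[(E)-prop-1-enyl] ketone (propenyl cis to isopropenyl) | C/C=C/[C@@H]1[C@H](C(C)=C)[C@H](OCOC)[C@@H](OCOC)[C@](C)(OCOC)C1=O | intermediate
20 | ethynyltrimethylsilane | C#C[Si](C)(C)C | starting material
21 | 1β-[(trimethylsilyl)ethynyl]-1α-hydroxy adduct of 19 | C/C=C/[C@@H]1[C@H](C(C)=C)[C@H](OCOC)[C@@H](OCOC)[C@](C)(OCOC)[C@@]1(O)C#C[Si](C)(C)C | intermediate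
22 | 1β-ethynyl-1α-hydroxy-6α-[(E)-prop-1-enyl]-7α-isopropenyl-8α,9β,10α-tris(methoxymethoxy)-10β-methylcyclohexane (oxy-Cope precursor) | C/C=C/[C@@H]1[C@H](C(C)=C)[C@H](OCOC)[C@@H](OCOC)[C@](C)(OCOC)[C@@]1(O)C#C | intermediate
23 | potassium alkoxide of 22 | [K+].C/C=C/[C@@H]1[C@H](C(C)=C)[C@H](OCOC)[C@@H](OCOC)[C@](C)(OCOC)[C@@]1([O-])C#C | intermediate
24 | potassium allenolate (C1(OK)=C2=C3 in the ten-membered ring, (E)-C5=C6) | [K+].[O-]C1=C=C[C@H](C)/C=C/[C@H](C(C)=C)[C@H](OCOC)[C@@H](OCOC)[C@]1(C)OCOC | intermediate
25 | (2Z,5E)-4-methyl-7-isopropenyl-8,9,10-tris(methoxymethoxy)-10-methylcyclodeca-2,5-dien-1-one (oxy-Cope product) | O=C1/C=C\[C@H](C)/C=C/[C@H](C(C)=C)[C@H](OCOC)[C@@H](OCOC)[C@]1(C)OCOC | intermediate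
26 | allylic alcohol (C7 bears C11(=C13H2)–C12H2OH) | O=C1/C=C\[C@H](C)/C=C/[C@H](C(CO)=C)[C@H](OCOC)[C@@H](OCOC)[C@]1(C)OCOC | intermediate
27 | enal (C12 aldehyde) | O=C1/C=C\[C@H](C)/C=C/[C@H](C(C=O)=C)[C@H](OCOC)[C@@H](OCOC)[C@]1(C)OCOC | intermediate
28 | acrylic acid (C12 carboxylic acid) | O=C1/C=C\[C@H](C)/C=C/[C@H](C(C(=O)O)=C)[C@H](OCOC)[C@@H](OCOC)[C@]1(C)OCOC | intermediate
29 | 5-iodo-12,6-lactone (trans-fused; C5–I anti to C6–O) | C=C1C(=O)O[C@@H]2[C@H](I)[C@@H](C)/C=C\C(=O)[C@@](C)(OCOC)[C@H](OCOC)[C@@H](OCOC)[C@@H]12 | intermediate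
30 | 8,9,10-tris(methoxymethoxy)-1-oxogermacra-2Z,11(13)-dien-12,6-olide | C=C1C(=O)O[C@@H]2C[C@@H](C)/C=C\C(=O)[C@@](C)(OCOC)[C@H](OCOC)[C@@H](OCOC)[C@@H]12 | intermediate
31 | 8,9,10-trihydroxy-1-oxogermacra-2Z,11(13)-dien-12,6-olide | C=C1C(=O)O[C@@H]2C[C@@H](C)/C=C\C(=O)[C@@](C)(O)[C@H](O)[C@@H](O)[C@@H]12 | intermediate
32 | (E)-crotonic anhydride | C/C=C/C(=O)OC(=O)/C=C/C | starting material
33 | CNP0223772.1: 8,9-bis[(E)-but-2-enoyloxy]-10-hydroxy-1-oxogermacra-2Z,11(13)-dien-12,6-olide | C=C1C(=O)O[C@@H]2C[C@@H](C)/C=C\C(=O)[C@@](C)(O)[C@H](OC(=O)/C=C/C)[C@@H](OC(=O)/C=C/C)[C@@H]12 | target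

**Count and risks**

Total step count: 20. Longest linear sequence: 20 steps, from (R)-carvone 1 to 33.

Steps most likely to fail:

Step 14. Proton transfer from the terminal alkyne, or drift of the allenolate to the fully conjugated trienolate, could erase the C4 centre and the 5,6-alkene. The potassium alkoxide could also fragment by loss of acetylide, or react through a boat-like geometry that leads to the 5Z, 4-epi series. The fallback runs the rearrangement without base. It sets out from 22: Me3SiOTf and 2,6-lutidine give the trimethylsilyl ether of 22 F1. Heating in o-dichlorobenzene at about 180 °C effects the neutral siloxy-Cope shift to the ten-membered cyclic siloxyallene F2. Cold dilute HCl in THF hydrolyses it and the route is rejoined at 25.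

Step 17. Iodonium formation on the hindered inner face of the medium-ring alkene may be too slow, and transannular capture by the C1 carbonyl oxygen or 6-endo closure may compete. The fallback makes the C6–O bond by syn-dihydroxylation and acyl substitution instead. It sets out from 28: OsO4 (cat.) with N-methylmorpholine N-oxide adds to C5=C6, the only electron-rich alkene, expected from the peripheral face that carries the C11 arm, to give the 5,6-dihydroxy acid F3. This lactonises onto the C6 hydroxyl to the 5-hydroxy-12,6-lactone F4. Thiocarbonyldiimidazole converts C5–OH into the imidazolyl thiocarbonate F5, and Bu3SnH removes it (Barton–McCombie deoxygenation), coming back to the route at 30.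

Step 15. The ene reaction may wander to the doubly allylic C7–H or to C4–H, and over-oxidation may set in. The fallback functionalises the methyl group by ene-type chlorination. It sets out from 25: NaOCl with CeCl3·7H2O in CH2Cl2/H2O gives the allylic chloride F6, which N-methylmorpholine N-oxide with KI (cat.) in MeCN oxidises to the enal. The route is rejoined at 27 and, after the NaClO2 stage of step 16, continues to 28.

Further compounds
F1 | step 14 | trimethylsilyl ether of 22 | C/C=C/[C@@H]1[C@H](C(C)=C)[C@H](OCOC)[C@@H](OCOC)[C@](C)(OCOC)[C@@]1(O[Si](C)(C)C)C#C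
F2 | step 14 | ten-membered cyclic siloxyallene (C1(OSiMe3)=C2=C3, (E)-C5=C6) | C[Si](C)(C)OC1=C=C[C@H](C)/C=C/[C@H](C(C)=C)[C@H](OCOC)[C@@H](OCOC)[C@]1(C)OCOC
F3 | step 17 | 5,6-dihydroxy acid from syn-dihydroxylation of 28 | O=C1/C=C\[C@H](C)[C@H](O)[C@@H](O)[C@H](C(C(=O)O)=C)[C@H](OCOC)[C@@H](OCOC)[C@]1(C)OCOC
F4 | step 17 | 5-hydroxy-12,6-lactone | C=C1C(=O)O[C@@H]2[C@@H](O)[C@@H](C)/C=C\C(=O)[C@@](C)(OCOC)[C@H](OCOC)[C@@H](OCOC)[C@@H]12
F5 | step 17 | C5 imidazolyl thiocarbonate of F4 | C=C1C(=O)O[C@@H]2[C@@H](OC(=S)n3ccnc3)[C@@H](C)/C=C\C(=O)[C@@](C)(OCOC)[C@H](OCOC)[C@@H](OCOC)[C@@H]12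
F6 | step 15 | allylic chloride (C7 bears C11(=C13H2)–C12H2Cl) | O=C1/C=C\[C@H](C)/C=C/[C@H](C(CCl)=C)[C@H](OCOC)[C@@H](OCOC)[C@]1(C)OCOC
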